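The bicyclo[3.2.1]octane is opened at the two bonds that tie its two-carbon bridge (C-6, C-7) to the bridgeheads C-5 (prenyl) and C-1 (methyl). These bridgeheads flank the bridging ketone C-8 and are the two alkylated ring carbons of a flat acylphloroglucinol; the bridge with its dimethylcarbinol is an oxidised prenyl unit. In the key step the lithium phenoxide of this acylphloroglucinol is C-alkylated at the prenylated carbon by an enantiopure epoxy-prenyl iodide, and the dearomatised enolate then opens the oxirane 5-exo through the methylated carbon, copying prenylation followed by epoxide cyclisation in the presumed biosynthesis. The (S)-oxirane carbon becomes C-7 and dictates both bridgeheads.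

Key step: step 6

Remark: atoms are numbered as in the bicyclo[3.2.1]octane name used here for the target (C-1 methyl bridgehead, C-2 to C-4 enolised triketone bridge, C-5 prenyl bridgehead, C-6 CH2, C-7 CH, C-8 ketone bridge); the target and its enol tautomers are treated as one compound.

Step 1
Reactants: 1 3-methylbut-2-en-1-ol (prenol)
Product: 3 [(2S)-3,3-dimethyloxiran-2-yl]methyl 4-methylbenzenesulfonate, via epoxy alcohol 2 (not isolated)
Conditions: Ti(OiPr)4 (cat.), L-(+)-DIPT (cat.), t-BuOOH, 4 Å MS, CH2Cl2, −20 °C; then TsCl, Et3N, DMAP (cat.), −10 °C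
Reagents that add atoms: tert-butyl hydroperoxide CC(C)(C)OO; 4-methylbenzenesulfonyl chloride Cc1ccc(cc1)S(Cl)(=O)=O
Why: Katsuki–Sharpless asymmetric epoxidation with the L-(+)-tartrate should deliver oxygen to the alkene face that gives the (S)-epoxy alcohol, and sulfonate ester formation in the same flask traps this water-soluble alcohol without touching the stereocentre.

Step 2
Reactants: 3 [(2S)-3,3-dimethyloxiran-2-yl]methyl 4-methylbenzenesulfonate
Product: 4 (2R)-2-(iodomethyl)-3,3-dimethyloxirane
Conditions: NaI, acetone, rt, dark
Reagents that add atoms: sodium iodide [Na+].[I-]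
Why: Finkelstein reaction, an SN2 exchange at the primary carbon that leaves the oxirane stereocentre untouched (the descriptor changes to R only through the sequence rule) and gives a softer electrophile for C-alkylation.

Step 3
Reactants: 5 (2R)-2-methylbutanoic acid
Product: 6 (2R)-2-methylbutanoyl chloride
Conditions: (COCl)2, DMF (cat.), CH2Cl2, 0 °C to rt
Reagents that add atoms: oxalyl chloride ClC(=O)C(Cl)=O
Why: Acid chloride formation through the Vilsmeier-type chloroiminium species runs without base at or below room temperature, so the α-stereocentre should be kept.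

Step 4
Reactants: 6 (2R)-2-methylbutanoyl chloride, 7 2-methylbenzene-1,3,5-triol
Product: 8 (2R)-2-methyl-1-(2,4,6-trihydroxy-3-methylphenyl)butan-1-one
Conditions: AlCl3, PhNO2/CH2Cl2, 0 °C to rt; aq. HCl
Reagents that add atoms: none
Why: Friedel–Crafts acylation in which the two free ring positions of 7 are equivalent, so one C-acyl regioisomer should form, the chelated aryl ketone resists a second acylation and the stereocentre is carried over from 6.

Step 5
Reactants: 8 (2R)-2-methyl-1-(2,4,6-trihydroxy-3-methylphenyl)butan-1-one, 9 1-bromo-3-methylbut-2-ene (prenyl bromide)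
Product: 10 (2R)-2-methyl-1-[2,4,6-trihydroxy-3-methyl-5-(3-methylbut-2-en-1-yl)phenyl]butan-1-one
Conditions: DBU, THF, 0 °C to rt
Reagents that add atoms: none
Why: Friedel–Crafts-type C-allylation of the phloroglucinol anion, in which the one remaining ring CH is the most nucleophilic carbon and re-aromatises after attack on the allylic bromide, while one equivalent of 9 limits gem-diprenylation.

Step 6
Reactants: 10 (2R)-2-methyl-1-[2,4,6-trihydroxy-3-methyl-5-(3-methylbut-2-en-1-yl)phenyl]butan-1-one, 4 (2R)-2-(iodomethyl)-3,3-dimethyloxirane
Product: 12 (1S,5S,7S)-2-hydroxy-7-(2-hydroxypropan-2-yl)-1-methyl-3-[(2R)-2-methylbutanoyl]-5-(3-methylbut-2-en-1-yl)bicyclo[3.2.1]oct-2-ene-4,8-dione, via alkylated epoxy dienone 11 (not isolated)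
Conditions: LiN(SiMe3)2 (3.1 equiv), THF, −78 °C; then 4, −78 to 0 °C; then 40 °C; aq. NH4Cl
Reagents that add atoms: none
Why: Proposed new method: the lithium phenoxide of 10 should be C-alkylated by the primary iodide 4 at the prenylated ring carbon (SN2, dearomatisation) to give 11, whose remaining dienolate then opens the oxirane at its secondary carbon through the methylated ring carbon with inversion, so that both bridge bonds form in one flask; the closest known reaction types are the alkylative dearomatisation–annulation of acylphloroglucinols with bis-electrophiles and the intramolecular enolate–epoxide alkylation that gives bridged ketones. The ring closure is 5-exo-tet (not 6-endo at the tertiary oxirane carbon, which basic conditions disfavour) and makes the cyclopentanone ring C-1/C-8/C-5/C-6/C-7 of the bicycle. C-7 is set by the (S)-oxirane through inversion, and C-1 and C-5 are tied to it because closure is feasible only with the oxirane exo, on the side of C-8 and away from the triketone bridge. The quaternary carbon made in the alkylation is not controlled, so 11 should form together with its epimer at that carbon, and only 11 can reach the exo transition state and go on to 12; the epimer would need the endo mode and should stay uncyclised or close through oxygen, so at most half of the correctly alkylated material can reach 12. The step needs carbon instead of oxygen attack twice (soft iodide, lithium counter-ion in THF, approach of the axial side chain perpendicular to the ring), alkylation at the prenylated and not the methylated carbon (expected by analogy with gem-diprenylation of such rings, but not secured) and closure through C-1 and not the acyl-bearing C-3 (the least nucleophilic carbon, which would also need the endo mode).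

Compound list
1 | 3-methylbut-2-en-1-ol (prenol) | CC(C)=CCO | starting material
2 | [(2S)-3,3-dimethyloxiran-2-yl]methanol | OC[C@@H]1OC1(C)C | intermediate
3 | [(2S)-3,3-dimethyloxiran-2-yl]methyl 4-methylbenzenesulfonate | Cc1ccc(cc1)S(=O)(=O)OC[C@@H]1OC1(C)C | intermediate
4 | (2R)-2-(iodomethyl)-3,3-dimethyloxirane | IC[C@@H]1OC1(C)C | intermediate
5 | (2R)-2-methylbutanoic acid | CC[C@@H](C)C(O)=O | starting material
6 | (2R)-2-methylbutanoyl chloride | CC[C@@H](C)C(Cl)=O | intermediate
7 | 2-methylbenzene-1,3,5-triol (2-methylphloroglucinol) | Cc1c(O)cc(O)cc1O | starting material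
8 | (2R)-2-methyl-1-(2,4,6-trihydroxy-3-methylphenyl)butan-1-one | CC[C@@H](C)C(=O)c1c(O)cc(O)c(C)c1O | intermediate
9 | 1-bromo-3-methylbut-2-ene (prenyl bromide) | CC(C)=CCBr | starting material
10 | (2R)-2-methyl-1-[2,4,6-trihydroxy-3-methyl-5-(3-methylbut-2-en-1-yl)phenyl]butan-1-one | CC[C@@H](C)C(=O)c1c(O)c(CC=C(C)C)c(O)c(C)c1O | intermediate
11 | (6S)-6-{[(2S)-3,3-dimethyloxiran-2-yl]methyl}-3,5-dihydroxy-4-methyl-2-[(2R)-2-methylbutanoyl]-6-(3-methylbut-2-en-1-yl)cyclohexa-2,4-dien-1-one (lithium salt in the flask) | CC[C@@H](C)C(=O)C1=C(O)C(C)=C(O)[C@](CC=C(C)C)(C[C@@H]2OC2(C)C)C1=O | intermediate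
12 | (1S,5S,7S)-2-hydroxy-7-(2-hydroxypropan-2-yl)-1-methyl-3-[(2R)-2-methylbutanoyl]-5-(3-methylbut-2-en-1-yl)bicyclo[3.2.1]oct-2-ene-4,8-dione | CC[C@@H](C)C(=O)C1=C(O)[C@@]2(C)C(=O)[C@](CC=C(C)C)(C[C@@H]2C(C)(C)O)C1=O | target

Total step count: 6. Longest linear sequence: 4 steps (steps 3, 4, 5 and 6, from acid 5).

Steps most likely to fail

Step 6 (Proposed new method). Several processes can divert it:
- attack through oxygen instead of carbon, either in the alkylation or in the oxirane opening;
- alkylation at the methylated instead of the prenylated ring carbon;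
- loss of the mismatched epimer at the new quaternary carbon, which is built into the design;
- retro-Claisen opening of the bridging ketone by the new tertiary alkoxide.

Fallback with known chemistry, setting out from 10 and coming back at 12: dearomative C-prenylation of 10 with 9 (KOH, H2O, 0 °C) gives the gem-diprenyl trione F1. Oxidative radical cyclisation of F1 under oxygen (Mn(OAc)3·2H2O, AcOH/EtOH, O2, rt) closes C-1 onto one prenyl group 5-exo and traps the tertiary radical as the hydroperoxide F2, which PPh3 reduces to 12. No element controls the sense of the bicycle in this sequence, so 12 would have to be separated from its diastereomer with the mirror-image core by preparative HPLC.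

Step 5. Over-alkylation to the gem-diprenyl compound and alkylation at oxygen may compete under basic conditions. Fallback, setting out from 8 and coming back at 10: acid-mediated Friedel–Crafts prenylation of the neutral phenol with 2-methylbut-3-en-2-ol and BF3·OEt2 in dioxane at rt, which cannot dearomatise the ring and should give 10 directly.

Step 4. The Lewis acid may erode the α-stereocentre of the acyl group through enolisation of the chelated ketone, and O-acylation or bis-acylation may compete. Fallback, setting out from 7 and 5 and coming back at 8: 7 is converted into the tris(methoxymethyl) ether F3 (MOMCl, iPr2NEt, CH2Cl2), and 5 into the Weinreb amide F4 (MeNHOMe·HCl, EDC, CH2Cl2). F3 is lithiated between two OMOM groups (n-BuLi, THF, 0 °C) and added to F4 to give the protected ketone F5; HCl in MeOH removes the MOM groups and returns 8.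

Further compounds
F1 | step 6 | 3,5-dihydroxy-4-methyl-2-[(2R)-2-methylbutanoyl]-6,6-bis(3-methylbut-2-en-1-yl)cyclohexa-2,4-dien-1-one | CC[C@@H](C)C(=O)C1=C(O)C(C)=C(O)C(CC=C(C)C)(CC=C(C)C)C1=O
F2 | step 6 | (1S,5S,7S)-7-(2-hydroperoxypropan-2-yl)-2-hydroxy-1-methyl-3-[(2R)-2-methylbutanoyl]-5-(3-methylbut-2-en-1-yl)bicyclo[3.2.1]oct-2-ene-4,8-dione | CC[C@@H](C)C(=O)C1=C(O)[C@@]2(C)C(=O)[C@](CC=C(C)C)(C[C@@H]2C(C)(C)OO)C1=O
F0 | step 5 | none | none
F3 | step 4 | 1,3,5-tris(methoxymethoxy)-2-methylbenzene | Cc1c(OCOC)cc(OCOC)cc1OCOC
F4 | step 4 | (2R)-N-methoxy-N,2-dimethylbutanamide | CC[C@@H](C)C(=O)N(C)OC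
F5 | step 4 | (2R)-2-methyl-1-[2,4,6-tris(methoxymethoxy)-3-methylphenyl]butan-1-one | CC[C@@H](C)C(=O)c1c(OCOC)cc(OCOC)c(C)c1OCOC
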